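(The numbers in the tables are calculated with made-up constants; the scatter is artificial.)

4 questions stood on this flask, and I took the solid substrate first, turning its question round: what would have to be true for none of it to remain?

| flask | solid substrate | coupling partner | remark | time |
|---|---|---|---|---|
| Tuesday's | 15 mM | 1.8 equiv | run made earlier |  |
| flask | 10 mM | 1.80 equiv |  | 12 min |

Tuesday's run (percent of the solid substrate charged)

| time / min | solid substrate / % | single product / % |
|---|---|---|
| 0.250 | 98.6 | 1.0 |
| 0.667 | 93.8 | 0.7 |
| 1.33 | 92.0 | 2.0 |
| 2.00 | 86.8 | 1.6 |
| 3.00 | 81.3 | 1.9 |
| 4.00 | 78.0 | 3.5 |

(readings scatter by 1 percentage point)

- solid substrate is a solid; its amount is given per volume of the solution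
- at the start none of the solid substrate is in solution

- how much solid substrate there is at 12 min, in percent of the solid substrate charged (only what is still solid)
- how much single product there is at 12 min, in percent of the solid substrate charged
- how much other mono adduct there is at 12 min, in percent of the solid substrate charged
- how much bis adduct there is at 12 min, in percent of the solid substrate charged

Tuesday's run lost 1.98 mM of solid by 2.00 min and 3.30 mM by 4.00 min, so its second step gave 0.667 of its first. If each equal step kept giving that fraction of the one before, the steps would sum to 5.94 mM. I called this the dissolving budget, the concentration of solid that passes into solution in total, and I held it as rough, each reading carrying 1 percentage point.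

Dividing the budget by the charge counts turnovers of the solid. For none to remain at 12 min in this flask the count had to reach 1, which meant a steady 0.833 mM/min, but Tuesday's second step ran slower, at 0.660 mM/min. Keeping Tuesday's budget in mM and taking it as reached by 12 min, this flask counted 0.594, so I committed to about 40.6% solid left.

The forecast said 48% solid (30% to 62%), the value that first-order decay through Tuesday's last reading gives, with 11% single product, 2% other mono adduct and 1.5% bis adduct. Its ground was a supposition, “If dissolution scales with solid surface, percent loss is about independent of loading”, whereas I held the budget in mM fixed.

This flask gave 54.5% solid, 6.56% single product, 15.3% other mono adduct and 7.09% bis adduct.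

starting material + coupling partner → other mono adduct (k = 0.872 /M/s); coupling partner + other mono adduct → bis adduct (k = 0.0178 /M/s); starting material + coupling partner → single product (k = 0.753 /M/s); coupling partner → decomposed reagent (k = 0.00540 /s); solid substrate ⇌ starting material, rate k5*(cs5 - [starting material]) while solid is left; crystals form when [starting material] > cs5 (solubility = 1.70 mM, k = 0.0121 /s); coupling partner + single product → bis adduct (k = 0.955 /M/s) So in this flask 4.55 mM had dissolved against my budget of 5.94 mM, a count of 0.455, and the solid still stood at 53.9% after 120 min. The neighbour charged with 25 mM of solid, at the same equivalents and time, counts 0.238 on the same budget, which leaves 76.2% solid. That flask gave 73.2%, with 6.71 mM dissolved, a count of 0.268.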